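**Retrosynthetic overview**
- Feature used: ring A (C1–C6) and ring B (C1′–C6′) are the same arene, 2,5-dimethylresorcinol, with O on C2/C4 and C2′/C4′ and Me on C3/C6 and C3′/C6′. The only skeletal carbons outside it are the depside carbonyl C7 (on C1) and the carboxyl carbon C7′ (on C1′).
- Key disconnection: both bonds of C7 are cut at once, C1–C7 and C7–O4′. This gives three components: the ring-A aryl iodide, carbon monoxide and the ring-B 4′-phenol (as its benzyl ester).
- C1′–C7′ is cut the same way (iodide + CO + benzyl alcohol). Both iodides are one compound, 4-iodo-2,5-dimethylresorcinol, capped either on oxygen (2 × Me) or on carbon (CO/BnOH).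
- That iodide comes from mono-iodination of the C2v-symmetric resorcinol (C2 blocked, C4/C6 homotopic), so no regiochemical question arises anywhere in the route.
- No ring is formed. Both benzene rings enter intact, and the last step only frees the acid by hydrogenolysis.

Key step: step 4

Remark: diffractaic acid has no stereocentre and no configurationally stable axis. The SMILES therefore carries no stereodescriptor and the route needs no stereocontrol.

**Step 1**
Reactants: 1 2,5-dimethylbenzene-1,3-diol (2,5-dimethylresorcinol, β-orcinol)
Product: 2 4-iodo-2,5-dimethylbenzene-1,3-diol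
Conditions: NIS (1.0 equiv), MeCN, −10 to 0 °C, dark
Reagents that add atoms: N-iodosuccinimide, O=C1CCC(=O)N1I
Why: Electrophilic aromatic iodination: C2 is blocked by methyl and C4/C6 are homotopic and activated by both hydroxyl groups, so only this mono-iodide can form, and exact stoichiometry at low temperature should hold back the second iodination.

**Step 2**
Reactants: 2 4-iodo-2,5-dimethylbenzene-1,3-diol
Product: 3 1-iodo-2,4-dimethoxy-3,6-dimethylbenzene (ring-A numbering: I on C1, OMe on C2 and C4, Me on C3 and C6)
Conditions: MeI (3 equiv), K2CO3 (3 equiv), DMF, rt to 40 °C
Reagents that add atoms: iodomethane, CI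
Why: Williamson ether synthesis: carbonate ionises both phenols, which are O-methylated by SN2 on MeI, and the aryl iodide is inert under these conditions.

**Step 3**
Reactants: 2 4-iodo-2,5-dimethylbenzene-1,3-diol
Product: 4 benzyl 2,4-dihydroxy-3,6-dimethylbenzoate
Conditions: PdCl2(dppf) (3 mol %), CO (5 bar), BnOH (10 equiv), Et3N (2 equiv), DMF, 80 °C
Reagents that add atoms: carbon monoxide, [C-]#[O+]; benzyl alcohol, OCc1ccccc1
Why: Palladium-catalysed alkoxycarbonylation of an aryl iodide (Heck carbonylation), a reaction type that tolerates free phenols: oxidative addition, CO insertion and alcoholysis by a large excess of the primary alcohol, which should outcompete the hindered phenolic OH groups that Et3N does not ionise in DMF.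

**Step 4**
Reactants: 3 1-iodo-2,4-dimethoxy-3,6-dimethylbenzene; 4 benzyl 2,4-dihydroxy-3,6-dimethylbenzoate
Product: 5 benzyl 4-[(2,4-dimethoxy-3,6-dimethylbenzoyl)oxy]-2-hydroxy-3,6-dimethylbenzoate (benzyl diffractaate)
Conditions: Pd(OAc)2 (5 mol %), Xantphos (6 mol %), DMAP (20 mol %), K2CO3 (1.5 equiv), 4 Å MS, CO (5 bar), 1,4-dioxane, 100 °C
Reagents that add atoms: carbon monoxide, [C-]#[O+]
Why: Palladium-catalysed aryloxycarbonylation (Heck-type carbonylative esterification) run as a three-component union: Pd(0) inserts into the C1–I bond of 3, CO inserts into the resulting aryl–Pd bond, and the metal-bound aroyl group is passed (DMAP as acyl-transfer co-catalyst) to the potassium 4-phenoxide of 4, so that C1–C7 and C7–O4′ are formed in one operation. The closest known reaction type is the phenoxycarbonylation of aryl iodides with substituted phenols, which is established for ortho-substituted partners. No ring is closed and no stereocentre is formed. The step needs chemoselectivity between the two hydroxyl groups of 4: 2-OH is locked in a hydrogen bond to the benzyl ester carbonyl and is flanked by 3-Me and the ester, so only the free and more acidic 4-OH should be ionised and acylated. It also needs CO insertion to outrun direct C–O coupling and hydrodeiodination, which the two ortho groups of 3 (2-OMe and 6-Me, which speed up migratory insertion by relief of strain), the CO pressure and the hydride-poor medium (carbonate base, no alcohol, no trialkylamine) should secure. The gain is that the most hindered carbonyl of the target is built on the metal in its activated form, so that no 2,6-disubstituted benzoate has to be hydrolysed and no 2,6-disubstituted benzoic acid has to be activated.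

**Step 5**
Reactants: 5 benzyl diffractaate
Product: 6 diffractaic acid, 4-[(2,4-dimethoxy-3,6-dimethylbenzoyl)oxy]-2-hydroxy-3,6-dimethylbenzoic acid
Conditions: H2 (1 atm), 10 % Pd/C, EtOAc, rt
Reagents that add atoms: none
Why: Catalytic hydrogenolysis of the benzylic C–O bond under neutral conditions: the aryl ester, the aryl methyl ethers and the phenol are inert, and no base or heat is present that could cleave the depside bond or decarboxylate the salicylic acid.

**Compound list**
1 | 2,5-dimethylbenzene-1,3-diol (β-orcinol) | Cc1cc(O)c(C)c(O)c1 | starting material
2 | 4-iodo-2,5-dimethylbenzene-1,3-diol | Cc1cc(O)c(C)c(O)c1I | intermediate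
3 | 1-iodo-2,4-dimethoxy-3,6-dimethylbenzene | COc1cc(C)c(I)c(OC)c1C | intermediate
4 | benzyl 2,4-dihydroxy-3,6-dimethylbenzoate | Cc1cc(O)c(C)c(O)c1C(=O)OCc1ccccc1 | intermediate
5 | benzyl diffractaate | COc1cc(C)c(C(=O)Oc2cc(C)c(C(=O)OCc3ccccc3)c(O)c2C)c(OC)c1C | intermediate
6 | diffractaic acid | COc1cc(C)c(C(=O)Oc2cc(C)c(C(=O)O)c(O)c2C)c(OC)c1C | target

Total step count: 5. Longest linear sequence: 4 (1 → 2 → 3 or 4 → 5 → 6).

**Steps most likely to fail**

1. **Step 4 (key step).** Acyl transfer from the doubly ortho-substituted metal-bound aroyl group to the ortho-methylated, weakly nucleophilic phenoxide may be slower than reductive loss of iodine or decay of the catalyst under CO. The fallback puts the C1 unit on ring A first and acylates in a separate event.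
   - It sets out from 3. Iodine–lithium exchange (n-BuLi, THF, −78 °C) should give 2,4-dimethoxy-3,6-dimethylphenyllithium F1.
   - F1 is quenched with CO2 and acidified to 2,4-dimethoxy-3,6-dimethylbenzoic acid F2.
   - Trifluoroacetic anhydride in toluene at rt should convert F2 into 2,4-dimethoxy-3,6-dimethylbenzoic trifluoroacetic anhydride F3.
   - F3 acylates the free 4-OH of 4 and comes back to the route at 5.

2. **Step 3.** The phenolic OH groups of substrate and product may compete with benzyl alcohol in the acyl-transfer event (oligomeric ester formation). The electron-rich iodide may also lose iodine by reduction. The fallback uses CO2 in place of CO, with no iodide and no metal catalyst.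
   - It sets out from 1. Kolbe–Schmitt carboxylation (KHCO3, CO2 pressure, glycerol, 130 °C; then cold dilute HCl) can only strike the homotopic C4/C6 positions and should give 2,4-dihydroxy-3,6-dimethylbenzoic acid F4.
   - Carboxylate-selective alkylation (BnBr, KHCO3, DMF, rt) comes back to the route at 4.

3. **Step 1.** Over-iodination at the second homotopic position, and acid- or light-induced loss of iodine from the free iodoresorcinol during handling, may erode the supply of the common iodide. The fallback caps first and iodinates afterwards.
   - It sets out from 1. Double O-methylation (MeI, K2CO3, DMF) should give 1,3-dimethoxy-2,5-dimethylbenzene F5.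
   - Iodination of F5 (NIS, cat. TFA, MeCN, 0 °C) again has only one possible site and comes back to the route at 3.
   - Ring B is then supplied through the fallback described for step 3, so that 2 is no longer needed.

**Further compounds**
F1 | step 4 | 2,4-dimethoxy-3,6-dimethylphenyllithium | COc1cc(C)c([Li])c(OC)c1C
F2 | step 4 | 2,4-dimethoxy-3,6-dimethylbenzoic acid | COc1cc(C)c(C(=O)O)c(OC)c1C
F3 | step 4 | 2,4-dimethoxy-3,6-dimethylbenzoic trifluoroacetic anhydride | COc1cc(C)c(C(=O)OC(=O)C(F)(F)F)c(OC)c1C
F4 | step 3 | 2,4-dihydroxy-3,6-dimethylbenzoic acid | Cc1cc(O)c(C)c(O)c1C(=O)O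
F5 | step 1 | 1,3-dimethoxy-2,5-dimethylbenzene | COc1cc(C)cc(OC)c1C
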